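## Retrosynthetic overview

- **Feature:** ring A (C4a to C8a) carries four contiguous substituents: C4 on C4a, O1 on C8a, the hydroxyalkyl chain on C8 and OH on C7. A vinylketene (C7, C4a, C5, C6) and an alkyl ynol ether (C8, C8a–O1) give exactly this pattern, and O1–C2–C3–C4 of ring C can tie the two partners together.
- **Key disconnection:** C7–C8 and C4a–C8a, leading back to a 2-substituted cyclobutenone tethered to the ynol ether. On heating, ring C closes first ([2+2]) and ring A second (6π). Ring B is present from the start.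
- **Cyclobutenone:** it is attached last and intact, by C4–C4a Negishi coupling of an alkylzinc with 2-bromocyclobutenone. An ynol ether would not survive halogenation or acid, and the enone would not survive n-BuLi.
- **Ynol ether and C3:** the ynol ether comes from the C2 alcohol, trichloroethylene and a side-chain iodide. C3 is set by lipase desymmetrisation of the 2-arylpropane-1,3-diol.
- **Ring B and endgame:** ring B comes from 2,4-dihydroxyphenylacetic acid, and its 1,1-dimethylallyl group from an aromatic Claisen rearrangement of the 4′-O-prenyl ether. One fluoride step ends the route.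

Key step: step 21

**Numbering and abbreviation:** isoflavan numbering is used throughout, with ring-B atoms primed. Ar = 4-[(tert-butyldimethylsilyl)oxy]-5-(2-methylbut-3-en-2-yl)-2-[(triisopropylsilyl)oxy]phenyl (protected ring B).

**Assumption:** the lipase of step 8 is taken to acetylate the pro-S hydroxymethyl arm of the prochiral diol. The sense is to be checked on the monoacetate before going on.

## Route

Step 1
Reactants: 1 2,4-dihydroxyphenylacetic acid
Product: 2 methyl 2-(2,4-dihydroxyphenyl)acetate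
Conditions: MeOH, H2SO4 (cat.), reflux
Reagents that add atoms: methanol, CO
Why: Fischer esterification in a large excess of methanol masks the acid and keeps the 2′-hydroxyl from closing to the benzofuranone.

Step 2
Reactants: 2 methyl 2-(2,4-dihydroxyphenyl)acetate; 3 prenyl bromide (1-bromo-3-methylbut-2-ene)
Product: 4 methyl 2-{2-hydroxy-4-[(3-methylbut-2-en-1-yl)oxy]phenyl}acetate
Conditions: 3 (1.0 equiv), K2CO3, acetone, rt
Reagents that add atoms: none
Why: Williamson ether synthesis; the 4′-phenoxide is unhindered whereas the 2′-hydroxyl sits next to the acetate side chain and is hydrogen-bonded to its carbonyl group, so mono-O-alkylation should fall on O4′ and any bis-ether is removed by chromatography.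

Step 3
Reactants: 4 methyl 2-{2-hydroxy-4-[(3-methylbut-2-en-1-yl)oxy]phenyl}acetate
Product: 5 methyl 2-{4-[(3-methylbut-2-en-1-yl)oxy]-2-[(triisopropylsilyl)oxy]phenyl}acetate
Conditions: TIPSCl, imidazole, DMF, rt
Reagents that add atoms: triisopropylsilyl chloride, CC(C)[Si](Cl)(C(C)C)C(C)C
Why: Silyl ether formation; the bulky, migration-resistant triisopropylsilyl group is chosen for O2′ because it shields C3′ in the next step and later sits close to alkoxides on the C2 and C4 arms.

Step 4
Reactants: 5 methyl 2-{4-[(3-methylbut-2-en-1-yl)oxy]-2-[(triisopropylsilyl)oxy]phenyl}acetate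
Product: 7 methyl 2-{4-hydroxy-5-(2-methylbut-3-en-2-yl)-2-[(triisopropylsilyl)oxy]phenyl}acetate, via ortho-dienone 6 (not isolated)
Conditions: PhNEt2, 190 °C, Ar
Reagents that add atoms: none
Why: Aromatic Claisen rearrangement, whose allyl inversion turns the prenyl ether into the 1,1-dimethylallyl group; of the two ortho positions C3′ is walled in by the OTIPS group and the para position is occupied, so the bond should form at C5′ and dienone 6 rearomatises by enolisation.

Step 5
Reactants: 7 methyl 2-{4-hydroxy-5-(2-methylbut-3-en-2-yl)-2-[(triisopropylsilyl)oxy]phenyl}acetate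
Product: 8 methyl 2-Ar-acetate
Conditions: TBSOTf, 2,6-lutidine, CH2Cl2, 0 °C → rt
Reagents that add atoms: tert-butyldimethylsilyl triflate, CC(C)(C)[Si](C)(C)OS(=O)(=O)C(F)(F)F
Why: Silylation with the reactive silyl triflate overcomes the hindrance of the phenol next to the quaternary carbon, which in turn shields this silyl ether from bases in the later steps.

Step 6
Reactants: 8 methyl 2-Ar-acetate
Product: 9 dimethyl 2-Ar-malonate
Conditions: LiHMDS (2.2 equiv), THF, −78 °C; ClCO2Me, −78 → 0 °C; NH4Cl aq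
Reagents that add atoms: methyl chloroformate, COC(=O)Cl
Why: Claisen-type C-acylation (methoxycarbonylation) of the ester enolate, the second equivalent of base taking up the more acidic malonate proton so that acylation goes to completion.

Step 7
Reactants: 9 dimethyl 2-Ar-malonate
Product: 10 2-Ar-propane-1,3-diol
Conditions: DIBAL-H (6 equiv), CH2Cl2, −78 → 0 °C; Rochelle salt
Reagents that add atoms: none
Why: Hydride reduction of both esters; the weakly basic, Lewis acidic aluminium hydride should reduce the aryl malonate rather than enolise it and leaves the aryl silyl ethers and the alkene alone.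

Step 8
Reactants: 10 2-Ar-propane-1,3-diol
Product: 11 (2S)-2-Ar-3-hydroxypropyl acetate
Conditions: Burkholderia cepacia lipase (immobilised), vinyl acetate, MTBE, 25 °C
Reagents that add atoms: vinyl acetate, C=COC(C)=O
Why: Enzymatic desymmetrisation by irreversible lipase transesterification; the enzyme tells apart the two enantiotopic hydroxymethyl arms of a 2-arylpropane-1,3-diol, a standard substrate class, and thereby sets C3, the acetylated arm becoming C2 and the free arm C4.

Step 9
Reactants: 11 (2S)-2-Ar-3-hydroxypropyl acetate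
Product: 12 (2S)-2-Ar-3-(tetrahydropyran-2-yloxy)propyl acetate (acetal epimers)
Conditions: 3,4-dihydro-2H-pyran, PPTS (cat.), CH2Cl2, rt
Reagents that add atoms: 3,4-dihydro-2H-pyran, C1=COCCC1
Why: Acid-catalysed acetalisation (THP ether); an acetal is chosen because, unlike an acyl or silyl group, it cannot migrate to the other arm under base, which would racemise C3.

Step 10
Reactants: 12 (2S)-2-Ar-3-(tetrahydropyran-2-yloxy)propyl acetate
Product: 13 (2R)-2-Ar-3-(tetrahydropyran-2-yloxy)propan-1-ol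
Conditions: DIBAL-H (2.5 equiv), CH2Cl2, −78 °C; Rochelle salt
Reagents that add atoms: none
Why: Reductive ester cleavage frees the C2 hydroxyl without the basic methanolysis that would endanger the aryl silyl ethers.

Step 11
Reactants: 13 (2R)-2-Ar-3-(tetrahydropyran-2-yloxy)propan-1-ol; 14 trichloroethylene
Product: 16 2-{(2S)-2-Ar-3-[(E)-1,2-dichlorovinyloxy]propoxy}tetrahydropyran, via dichloroacetylene 15 (not isolated)
Conditions: KH, THF, 0 °C; 14, −50 °C → rt
Reagents that add atoms: none
Why: Base-induced dehydrochlorination of trichloroethylene followed by anti addition of the alkoxide to the dichloroacetylene so formed, the standard entry to ynol ether precursors; the acetal, the alkene and the hindered aryl silyl ethers are inert to the short-lived potassium alkoxide.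

Step 12
Reactants: 16 2-{(2S)-2-Ar-3-[(E)-1,2-dichlorovinyloxy]propoxy}tetrahydropyran
Product: 17 (2S)-2-Ar-3-[(E)-1,2-dichlorovinyloxy]propan-1-ol
Conditions: PPTS, MeOH, 40 °C
Reagents that add atoms: none
Why: Acid-catalysed transacetalisation; the electron-poor dichlorovinyl ether and the aryl silyl ethers tolerate mild acid, and the C4 hydroxyl is freed now because no acid can be used once the ynol ether exists.

Step 13
Reactants: 18 3-methylbutane-1,3-diol
Product: 19 4-iodo-2-methylbutan-2-ol
Conditions: I2, PPh3, imidazole, CH2Cl2, 0 °C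
Reagents that add atoms: iodine, II
Why: Appel iodination is selective for the primary hydroxyl because the tertiary one cannot undergo the SN2 displacement.

Step 14
Reactants: 19 4-iodo-2-methylbutan-2-ol
Product: 20 triethyl[(4-iodo-2-methylbutan-2-yl)oxy]silane
Conditions: TESOTf, 2,6-lutidine, CH2Cl2, −78 → 0 °C
Reagents that add atoms: triethylsilyl triflate, CC[Si](CC)(CC)OS(=O)(=O)C(F)(F)F
Why: Silylation with a silyl triflate, as a tertiary alcohol requires; the hydroxyl must be blocked because it would otherwise trap ketene carbon C7 as a six-membered lactone in the key step.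

Step 15
Reactants: 17 (2S)-2-Ar-3-[(E)-1,2-dichlorovinyloxy]propan-1-ol; 20 triethyl[(4-iodo-2-methylbutan-2-yl)oxy]silane
Product: 22 (2S)-2-Ar-3-{[5-methyl-5-(triethylsilyloxy)hex-1-yn-1-yl]oxy}propan-1-ol, via dilithio alkoxide acetylide 21 (not isolated)
Conditions: 17 added to n-BuLi (3.3 equiv), THF, −78 → −40 °C; 20 (1.5 equiv), HMPA, −78 °C → rt; NaHCO3 aq
Reagents that add atoms: n-butyllithium, [Li]CCCC (lithium in 21 only)
Why: Elimination of HCl and chlorine–lithium exchange turn the dichlorovinyl ether into the lithium alkoxyacetylide while one equivalent of base deprotonates the hydroxyl, and this alkynol-type dianion is alkylated by the primary iodide at the far more nucleophilic acetylide carbon (acetylide alkylation), forming the C8–side-chain bond.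

Step 16
Reactants: 22 (2S)-2-Ar-3-{[5-methyl-5-(triethylsilyloxy)hex-1-yn-1-yl]oxy}propan-1-ol
Product: 24 (2R)-2-Ar-3-iodopropyl 5-methyl-5-(triethylsilyloxy)hex-1-yn-1-yl ether, via mesylate 23 (not isolated)
Conditions: MsCl, Et3N, CH2Cl2, −20 °C; then NaI, NaHCO3, acetone, 50 °C
Reagents that add atoms: methanesulfonyl chloride, CS(=O)(=O)Cl (in 23 only); sodium iodide, [Na+].[I-]
Why: Sulfonylation followed by Finkelstein-type SN2 displacement keeps the medium basic or neutral and free of electrophilic iodine, the conditions an acid- and halogen-sensitive ynol ether tolerates, and stays far below its retro-ene temperature.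

Step 17
Reactants: 25 3-oxocyclobutane-1-carboxylic acid
Product: 26 3-bromocyclobutan-1-one
Conditions: HgO, Br2, MgSO4, CH2Cl2, reflux
Reagents that add atoms: bromine, BrBr
Why: Hunsdiecker-type bromodecarboxylation (Cristol–Firth modification) replaces the carboxyl group by bromine β to the ketone.

Step 18
Reactants: 26 3-bromocyclobutan-1-one
Product: 27 cyclobut-2-en-1-one
Conditions: n-Bu3N, neat, rt, reduced pressure, product collected at −78 °C
Reagents that add atoms: none
Why: E1cB dehydrobromination of the β-bromo ketone, the volatile enone being distilled out of the base as it forms.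

Step 19
Reactants: 27 cyclobut-2-en-1-one
Product: 29 2-bromocyclobut-2-en-1-one, via 2,3-dibromocyclobutanone 28 (not isolated)
Conditions: Br2, CH2Cl2, −78 °C; Et3N, −78 → 0 °C
Reagents that add atoms: bromine, BrBr
Why: Bromination–dehydrobromination, the standard α-bromination of enones; the base removes the more acidic proton at C2 of 28 and the β-bromide leaves, so the halogen ends on the α-carbon.

Step 20
Reactants: 24 (2R)-2-Ar-3-iodopropyl 5-methyl-5-(triethylsilyloxy)hex-1-yn-1-yl ether; 29 2-bromocyclobut-2-en-1-one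
Product: 31 2-[(2R)-2-Ar-3-{[5-methyl-5-(triethylsilyloxy)hex-1-yn-1-yl]oxy}propyl]cyclobut-2-en-1-one, via alkylzinc iodide 30 (not isolated)
Conditions: Zn dust (I2-activated), DMA, 30 °C, solution decanted from excess Zn; 29, Pd(OAc)2 (4 mol %), SPhos (8 mol %), THF, 0 °C → rt
Reagents that add atoms: zinc, [Zn] (in 30 only)
Why: Negishi coupling; zinc inserts into the primary C–I bond to give a reagent too unreactive to touch the ynol ether, the silyl ethers or an enone by itself, and zerovalent palladium inserts into the C–Br bond of the α-bromo enone, a class of electrophile for which α-alkylation with alkylzinc halides is established, so C4–C4a forms under neutral conditions with C3 untouched.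

Step 21
Reactants: 31 2-[(2R)-2-Ar-3-{[5-methyl-5-(triethylsilyloxy)hex-1-yn-1-yl]oxy}propyl]cyclobut-2-en-1-one
Product: 36 (3R)-3-Ar-8-[3-methyl-3-(triethylsilyloxy)butyl]chroman-7-ol, via vinylketene 32 (not isolated), via fused vinylcyclobutenone 33 (not isolated), via dienylketene 34 (not isolated), via cyclohexadienone 35 (not isolated)
Conditions: PhMe (5 mM, degassed, base-washed glass), 80 °C until 31 is consumed; then 110 °C
Reagents that add atoms: none
Why: Proposed new method: heating opens the cyclobutenone of 31 by 4π electrocyclic cleavage of C6–C7 to vinylketene 32, whose C7=C4a bond adds across the tethered ynol ether in a polarity-matched [2+2] step (nucleophilic C8 to ketene carbon C7, oxygen-stabilised C8a to C4a) to give 33, which reopens by 4π cleavage of C7–C4a to dienylketene 34 and closes by 6π electrocyclisation (C6–C7) to dienone 35, the keto tautomer of phenol 36. The closest known reaction type is the intermolecular Danheiser benzannulation of cyclobutenones with alkoxyalkynes, together with intramolecular ketene [2+2] cycloadditions through short tethers; what is new is joining the two partners through C4–C3–C2–O1. Ring C closes in the [2+2] step as the six-membered ring of a fused 2-oxabicyclo[4.2.0]octenone (C4a–C8a bond), and ring A closes by the disrotatory 6π electrocyclisation followed by enolisation. No lasting stereocentre is created, since C4a of 33 is transient and C3 is a spectator as long as its hydrogen is not transferred. The step needs regiocontrol, which ynol-ether polarity and tether length impose in the same sense, inward rotation of the vinyl group when 33 opens, which ring C enforces because C4 and O1 must stay cis on C4a=C8a, and chemoselectivity over retro-ene transfer of the C3 hydrogen and over ketene dimerisation, which the 80 °C first stage (the ynol ether is consumed before the bath is raised) and the high dilution are meant to secure.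

Step 22
Reactants: 36 (3R)-3-Ar-8-[3-methyl-3-(triethylsilyloxy)butyl]chroman-7-ol
Product: 37 (3R)-3-[2,4-dihydroxy-5-(2-methylbut-3-en-2-yl)phenyl]-8-(3-hydroxy-3-methylbutyl)chroman-7-ol (target)
Conditions: TBAF, AcOH (6 equiv each), THF, rt → 40 °C
Reagents that add atoms: none
Why: Fluoride desilylation removes the two aryl silyl ethers and the tertiary triethylsilyl ether in one operation, the acetic acid buffer keeping the electron-rich phenols protonated and avoiding the strong acid that would cyclise the hydroxyalkyl or dimethylallyl chains onto their neighbouring phenols.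

## Compound list

1 | 2,4-dihydroxyphenylacetic acid | OC(=O)Cc1ccc(O)cc1O | starting material
2 | methyl 2-(2,4-dihydroxyphenyl)acetate | COC(=O)Cc1ccc(O)cc1O | intermediate
3 | prenyl bromide (1-bromo-3-methylbut-2-ene) | CC(C)=CCBr | starting material
4 | methyl 2-{2-hydroxy-4-[(3-methylbut-2-en-1-yl)oxy]phenyl}acetate | COC(=O)Cc1ccc(OCC=C(C)C)cc1O | intermediate
5 | methyl 2-{4-[(3-methylbut-2-en-1-yl)oxy]-2-[(triisopropylsilyl)oxy]phenyl}acetate | COC(=O)Cc1ccc(OCC=C(C)C)cc1O[Si](C(C)C)(C(C)C)C(C)C | intermediate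
6 | ortho-dienone, methyl 2-[3-(2-methylbut-3-en-2-yl)-4-oxo-6-(triisopropylsilyloxy)cyclohexa-1,5-dien-1-yl]acetate | COC(=O)CC1=CC(C(C)(C)C=C)C(=O)C=C1O[Si](C(C)C)(C(C)C)C(C)C | intermediate
7 | methyl 2-{4-hydroxy-5-(2-methylbut-3-en-2-yl)-2-[(triisopropylsilyl)oxy]phenyl}acetate | COC(=O)Cc1cc(C(C)(C)C=C)c(O)cc1O[Si](C(C)C)(C(C)C)C(C)C | intermediate
8 | methyl 2-Ar-acetate | COC(=O)Cc1cc(C(C)(C)C=C)c(O[Si](C)(C)C(C)(C)C)cc1O[Si](C(C)C)(C(C)C)C(C)C | intermediate
9 | dimethyl 2-Ar-malonate | COC(=O)C(C(=O)OC)c1cc(C(C)(C)C=C)c(O[Si](C)(C)C(C)(C)C)cc1O[Si](C(C)C)(C(C)C)C(C)C | intermediate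
10 | 2-Ar-propane-1,3-diol | C=CC(C)(C)c1cc(C(CO)CO)c(O[Si](C(C)C)(C(C)C)C(C)C)cc1O[Si](C)(C)C(C)(C)C | intermediate
11 | (2S)-2-Ar-3-hydroxypropyl acetate | C=CC(C)(C)c1cc([C@@H](CO)COC(C)=O)c(O[Si](C(C)C)(C(C)C)C(C)C)cc1O[Si](C)(C)C(C)(C)C | intermediate
12 | (2S)-2-Ar-3-(tetrahydropyran-2-yloxy)propyl acetate (acetal epimers) | C=CC(C)(C)c1cc([C@@H](COC2CCCCO2)COC(C)=O)c(O[Si](C(C)C)(C(C)C)C(C)C)cc1O[Si](C)(C)C(C)(C)C | intermediate
13 | (2R)-2-Ar-3-(tetrahydropyran-2-yloxy)propan-1-ol | C=CC(C)(C)c1cc([C@@H](COC2CCCCO2)CO)c(O[Si](C(C)C)(C(C)C)C(C)C)cc1O[Si](C)(C)C(C)(C)C | intermediate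
14 | trichloroethylene | ClC=C(Cl)Cl | starting material
15 | dichloroacetylene | ClC#CCl | intermediate
16 | 2-{(2S)-2-Ar-3-[(E)-1,2-dichlorovinyloxy]propoxy}tetrahydropyran | C=CC(C)(C)c1cc([C@@H](COC2CCCCO2)CO/C(Cl)=C\Cl)c(O[Si](C(C)C)(C(C)C)C(C)C)cc1O[Si](C)(C)C(C)(C)C | intermediate
17 | (2S)-2-Ar-3-[(E)-1,2-dichlorovinyloxy]propan-1-ol | C=CC(C)(C)c1cc([C@@H](CO)CO/C(Cl)=C\Cl)c(O[Si](C(C)C)(C(C)C)C(C)C)cc1O[Si](C)(C)C(C)(C)C | intermediate
18 | 3-methylbutane-1,3-diol | CC(C)(O)CCO | starting material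
19 | 4-iodo-2-methylbutan-2-ol | CC(C)(O)CCI | intermediate
20 | triethyl[(4-iodo-2-methylbutan-2-yl)oxy]silane | CC[Si](CC)(CC)OC(C)(C)CCI | intermediate
21 | dilithio species, lithium (2S)-2-Ar-3-(lithioethynyloxy)propan-1-olate | C=CC(C)(C)c1cc([C@@H](CO[Li])COC#C[Li])c(O[Si](C(C)C)(C(C)C)C(C)C)cc1O[Si](C)(C)C(C)(C)C | intermediate
22 | (2S)-2-Ar-3-{[5-methyl-5-(triethylsilyloxy)hex-1-yn-1-yl]oxy}propan-1-ol | C=CC(C)(C)c1cc([C@@H](CO)COC#CCCC(C)(C)O[Si](CC)(CC)CC)c(O[Si](C(C)C)(C(C)C)C(C)C)cc1O[Si](C)(C)C(C)(C)C | intermediate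
23 | (2R)-2-Ar-3-{[5-methyl-5-(triethylsilyloxy)hex-1-yn-1-yl]oxy}propyl methanesulfonate | C=CC(C)(C)c1cc([C@@H](COS(C)(=O)=O)COC#CCCC(C)(C)O[Si](CC)(CC)CC)c(O[Si](C(C)C)(C(C)C)C(C)C)cc1O[Si](C)(C)C(C)(C)C | intermediate
24 | (2R)-2-Ar-3-iodopropyl 5-methyl-5-(triethylsilyloxy)hex-1-yn-1-yl ether | C=CC(C)(C)c1cc([C@@H](CI)COC#CCCC(C)(C)O[Si](CC)(CC)CC)c(O[Si](C(C)C)(C(C)C)C(C)C)cc1O[Si](C)(C)C(C)(C)C | intermediate
25 | 3-oxocyclobutane-1-carboxylic acid | O=C1CC(C(=O)O)C1 | starting material
26 | 3-bromocyclobutan-1-one | O=C1CC(Br)C1 | intermediate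
27 | cyclobut-2-en-1-one | O=C1C=CC1 | intermediate
28 | 2,3-dibromocyclobutan-1-one | O=C1CC(Br)C1Br | intermediate
29 | 2-bromocyclobut-2-en-1-one | O=C1CC=C1Br | intermediate
30 | [(2R)-2-Ar-3-{[5-methyl-5-(triethylsilyloxy)hex-1-yn-1-yl]oxy}propyl]zinc iodide | C=CC(C)(C)c1cc([C@@H](C[Zn]I)COC#CCCC(C)(C)O[Si](CC)(CC)CC)c(O[Si](C(C)C)(C(C)C)C(C)C)cc1O[Si](C)(C)C(C)(C)C | intermediate
31 | 2-[(2R)-2-Ar-3-{[5-methyl-5-(triethylsilyloxy)hex-1-yn-1-yl]oxy}propyl]cyclobut-2-en-1-one (key-step precursor) | C=CC(C)(C)c1cc([C@@H](CC2=CCC2=O)COC#CCCC(C)(C)O[Si](CC)(CC)CC)c(O[Si](C(C)C)(C(C)C)C(C)C)cc1O[Si](C)(C)C(C)(C)C | intermediate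
32 | vinylketene, 2-[(2R)-2-Ar-3-{[5-methyl-5-(triethylsilyloxy)hex-1-yn-1-yl]oxy}propyl]buta-1,3-dien-1-one | C=CC(C)(C)c1cc([C@@H](CC(C=C)=C=O)COC#CCCC(C)(C)O[Si](CC)(CC)CC)c(O[Si](C(C)C)(C(C)C)C(C)C)cc1O[Si](C)(C)C(C)(C)C | intermediate
33 | (4R)-4-Ar-6-ethenyl-8-[3-methyl-3-(triethylsilyloxy)butyl]-2-oxabicyclo[4.2.0]oct-1(8)-en-7-one (C6 configuration transient, not specified) | C=CC(C)(C)c1cc([C@@H]2COC3=C(CCC(C)(C)O[Si](CC)(CC)CC)C(=O)C3(C=C)C2)c(O[Si](C(C)C)(C(C)C)C(C)C)cc1O[Si](C)(C)C(C)(C)C | intermediate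
34 | dienylketene, 2-[(3R)-3-Ar-5-ethenyl-3,4-dihydro-2H-pyran-6-yl]-5-methyl-5-(triethylsilyloxy)hex-1-en-1-one | C=CC(C)(C)c1cc([C@@H]2COC(C(CCC(C)(C)O[Si](CC)(CC)CC)=C=O)=C(C=C)C2)c(O[Si](C(C)C)(C(C)C)C(C)C)cc1O[Si](C)(C)C(C)(C)C | intermediate
35 | (3R)-3-Ar-8-[3-methyl-3-(triethylsilyloxy)butyl]-3,4-dihydro-2H-chromen-7(6H)-one | C=CC(C)(C)c1cc([C@@H]2COC3=C(CCC(C)(C)O[Si](CC)(CC)CC)C(=O)CC=C3C2)c(O[Si](C(C)C)(C(C)C)C(C)C)cc1O[Si](C)(C)C(C)(C)C | intermediate
36 | (3R)-3-Ar-8-[3-methyl-3-(triethylsilyloxy)butyl]chroman-7-ol (key-step product) | C=CC(C)(C)c1cc([C@@H]2COc3c(ccc(O)c3CCC(C)(C)O[Si](CC)(CC)CC)C2)c(O[Si](C(C)C)(C(C)C)C(C)C)cc1O[Si](C)(C)C(C)(C)C | intermediate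
37 | (3R)-3-[2,4-dihydroxy-5-(2-methylbut-3-en-2-yl)phenyl]-8-(3-hydroxy-3-methylbutyl)chroman-7-ol | C=CC(C)(C)c1cc([C@@H]2COc3c(ccc(O)c3CCC(C)(C)O)C2)c(O)cc1O | target

## Step count

Total step count: 22.
Longest linear sequence: 17 (steps 1–12, 15, 16, 20, 21, 22).

## Steps most likely to fail

**1. Step 21 (tethered benzannulation).**
- What may go wrong: the four-atom tether may not let the ketene and the alkyne reach the [2+2] geometry. Vinylketene 32 would then simply reclose or dimerise. Alternatively, the ynol ether may be lost by retro-ene transfer of the benzylic C3 hydrogen before it is captured, which would also erase the stereocentre.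
- Fallback (known chemistry): ring A is made as a separate arene and ring C is closed by etherification. It sets out from 11 and 20 and comes back at 36.
- Appel iodination of 11 (I2, PPh3, imidazole) gives (2R)-2-Ar-3-iodopropyl acetate F1, and zinc dust converts it into [(2R)-3-acetoxy-2-Ar-propyl]zinc iodide F2. In parallel, commercial 2-iodoresorcinol is brominated para to one hydroxyl (NBS, MeCN, 0 °C) to 4-bromo-2-iodobenzene-1,3-diol F3 and acetylated (Ac2O, pyridine) to 4-bromo-2-iodo-1,3-phenylene diacetate F4. The reagent made from 20 and zinc, [3-methyl-3-(triethylsilyloxy)butyl]zinc iodide F5, is coupled at the more reactive C–I bond of F4 (Negishi, PdCl2(dppf)) to give 4-bromo-2-[3-methyl-3-(triethylsilyloxy)butyl]-1,3-phenylene diacetate F6. A second Negishi coupling of F2 with the C–Br bond of F6 (Pd(OAc)2, SPhos) forms C4–C4a and gives the triacetate F7. DIBAL-H at −78 °C removes the three acetyl groups to give the resorcinol alcohol F8. Mitsunobu cyclisation (PPh3, DIAD, THF, high dilution), in which only the C8a hydroxyl can reach C2, closes ring C and gives 36.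

**2. Step 20 (Negishi coupling with 2-bromocyclobutenone).**
- What may go wrong: the strained bromo enone may be consumed by polymerisation or conjugate addition faster than zerovalent palladium inserts. The zinc reagent may be protonated, or the zinc salts may hydrate the ynol ether.
- Fallback: the four-membered ring is brought in at the alcohol oxidation level. It sets out from 30 and comes back at 31.
- Commercial 2-hydroxycyclobutanone is silylated (TMSCl, Et3N) to 2-(trimethylsilyloxy)cyclobutan-1-one F9. Kinetic deprotonation at the unsubstituted α-carbon (LDA, −78 °C) and trapping with N-(5-chloropyridin-2-yl)bis(trifluoromethanesulfonimide) gives 4-(trimethylsilyloxy)cyclobut-1-en-1-yl triflate F10. Negishi coupling of this ordinary alkenyl triflate with 30 (PdCl2(dppf), THF) gives the allylic silyl ether F11. Brief methanolysis (K2CO3, MeOH, 0 °C) frees the cyclobutenol F12 without touching the hindered aryl silyl ethers or the ynol ether. MnO2 in CH2Cl2 then oxidises the allylic alcohol to 31.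

**3. Step 15 (ynol ether from the hydroxy dichlorovinyl ether).**
- What may go wrong: the lithium alkoxide on the C4 arm may add to the transient chloroalkynyl ether. It may also take over the neighbouring aryl silyl group, or be O-alkylated by 20 in HMPA.
- Fallback: the C4 arm is carried as a bromide, so that no alkoxide is present. It sets out from 17 and comes back at 24.
- Appel bromination of 17 (CBr4, PPh3) gives (2R)-2-Ar-3-bromopropyl (E)-1,2-dichlorovinyl ether F13. n-BuLi (2.2 equiv, −78 °C) should attack the dichlorovinyl ether much faster than a primary alkyl bromide and gives the lithium alkoxyacetylide F14. Alkylation with an excess of the unbranched iodide 20 (HMPA) gives the bromo ynol ether F15, and Finkelstein exchange (NaI, acetone, 50 °C) gives 24.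

## Further compounds

F1 | step 21 | (2R)-2-Ar-3-iodopropyl acetate | C=CC(C)(C)c1cc([C@@H](CI)COC(C)=O)c(O[Si](C(C)C)(C(C)C)C(C)C)cc1O[Si](C)(C)C(C)(C)C
F2 | step 21 | [(2R)-3-acetoxy-2-Ar-propyl]zinc iodide | C=CC(C)(C)c1cc([C@@H](C[Zn]I)COC(C)=O)c(O[Si](C(C)C)(C(C)C)C(C)C)cc1O[Si](C)(C)C(C)(C)C
F3 | step 21 | 4-bromo-2-iodobenzene-1,3-diol | Oc1ccc(Br)c(O)c1I
F4 | step 21 | 4-bromo-2-iodo-1,3-phenylene diacetate | CC(=O)Oc1ccc(Br)c(OC(C)=O)c1I
F5 | step 21 | [3-methyl-3-(triethylsilyloxy)butyl]zinc iodide | CC[Si](CC)(CC)OC(C)(C)CC[Zn]I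
F6 | step 21 | 4-bromo-2-[3-methyl-3-(triethylsilyloxy)butyl]-1,3-phenylene diacetate | CC(=O)Oc1ccc(Br)c(OC(C)=O)c1CCC(C)(C)O[Si](CC)(CC)CC
F7 | step 21 | triacetate, 4-[(2R)-3-acetoxy-2-Ar-propyl]-2-[3-methyl-3-(triethylsilyloxy)butyl]-1,3-phenylene diacetate | C=CC(C)(C)c1cc([C@@H](Cc2ccc(OC(C)=O)c(CCC(C)(C)O[Si](CC)(CC)CC)c2OC(C)=O)COC(C)=O)c(O[Si](C(C)C)(C(C)C)C(C)C)cc1O[Si](C)(C)C(C)(C)C
F8 | step 21 | resorcinol alcohol, 4-[(2R)-2-Ar-3-hydroxypropyl]-2-[3-methyl-3-(triethylsilyloxy)butyl]benzene-1,3-diol | C=CC(C)(C)c1cc([C@@H](Cc2ccc(O)c(CCC(C)(C)O[Si](CC)(CC)CC)c2O)CO)c(O[Si](C(C)C)(C(C)C)C(C)C)cc1O[Si](C)(C)C(C)(C)C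
F9 | step 20 | 2-(trimethylsilyloxy)cyclobutan-1-one | C[Si](C)(C)OC1CCC1=O
F10 | step 20 | 4-(trimethylsilyloxy)cyclobut-1-en-1-yl trifluoromethanesulfonate | C[Si](C)(C)OC1CC=C1OS(=O)(=O)C(F)(F)F
F11 | step 20 | allylic silyl ether, {2-[(2R)-2-Ar-3-{[5-methyl-5-(triethylsilyloxy)hex-1-yn-1-yl]oxy}propyl]cyclobut-2-en-1-yl}oxytrimethylsilane (carbinol epimers) | C=CC(C)(C)c1cc([C@@H](CC2=CCC2O[Si](C)(C)C)COC#CCCC(C)(C)O[Si](CC)(CC)CC)c(O[Si](C(C)C)(C(C)C)C(C)C)cc1O[Si](C)(C)C(C)(C)C
F12 | step 20 | cyclobutenol, 2-[(2R)-2-Ar-3-{[5-methyl-5-(triethylsilyloxy)hex-1-yn-1-yl]oxy}propyl]cyclobut-2-en-1-ol (carbinol epimers) | C=CC(C)(C)c1cc([C@@H](CC2=CCC2O)COC#CCCC(C)(C)O[Si](CC)(CC)CC)c(O[Si](C(C)C)(C(C)C)C(C)C)cc1O[Si](C)(C)C(C)(C)C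
F13 | step 15 | (2R)-2-Ar-3-bromopropyl (E)-1,2-dichlorovinyl ether | C=CC(C)(C)c1cc([C@@H](CBr)CO/C(Cl)=C\Cl)c(O[Si](C(C)C)(C(C)C)C(C)C)cc1O[Si](C)(C)C(C)(C)C
F14 | step 15 | lithium alkoxyacetylide, {[(2R)-2-Ar-3-bromopropoxy]ethynyl}lithium | C=CC(C)(C)c1cc([C@@H](CBr)COC#C[Li])c(O[Si](C(C)C)(C(C)C)C(C)C)cc1O[Si](C)(C)C(C)(C)C
F15 | step 15 | bromo ynol ether, (2R)-2-Ar-3-bromopropyl 5-methyl-5-(triethylsilyloxy)hex-1-yn-1-yl ether | C=CC(C)(C)c1cc([C@@H](CBr)COC#CCCC(C)(C)O[Si](CC)(CC)CC)c(O[Si](C(C)C)(C(C)C)C(C)C)cc1O[Si](C)(C)C(C)(C)C
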